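**Retrosynthetic overview**

1. Ferutinine ⇒ (ester C–O) jaeschkeanadiol + O-protected 4-hydroxybenzoic acid; the C6 carbinol ⇒ C6 ketone, reduced by hydride delivered from the C4 hydroxyl.
2. Ring B ⇒ one (4+3) operation: a Brook-rearrangement-mediated [3+4] annulation that joins C6–C5=C1 of a cyclopentenyl acylsilane to C7–C10 of buta-1,3-dien-2-olate (bonds C6–C7 and C1–C10). The C8 enolate oxygen it leaves is exchanged for methyl through the enol triflate.
3. Enabling feature: in ring B the C6 oxygen and the C8=C9 double bond flank the single methylene C7, so with C6 at the enol level ring B is a cyclohepta-1,4-diene (C5=C6, C8=C9), the signature of a cis-divinylcyclopropane Cope shift. The 1,3-related oxygens on C4 and C6 let one silicon atom act as acyl silicon, tether and β-face-blocking temporary ring; it is removed in step 10.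
4. The acylsilane ⇒ (S)-terpinen-4-ol: its ten carbons become C1–C6, the C1 methyl and the isopropyl group, and its carbinol centre becomes C4 (ozonolysis, then aldol ring contraction).
5. Ring order: ring A (step 3); temporary dioxasilinane (step 5, contracted in step 6, re-expanded in step 8); ring B (step 8).

Key step: step 8

Remark: daucane numbering is used (C1 = methyl-bearing ring-fusion carbon, C2/C3 = ring A methylenes, C4 = carbinol carbon, C5 = ring-fusion CH, C6 = ester-bearing carbon, C7 = CH2, C8 = methyl-bearing alkene carbon, C9 = alkene CH, C10 = CH2; ring A = five-membered, ring B = seven-membered; β = face of the C1 methyl); compounds 1, 12 and 21 are assumed to be purchased.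

**Step 1**
Reactants: 1 (S)-(+)-terpinen-4-ol
Product: 2 trimethyl{[(1S)-4-methyl-1-(propan-2-yl)cyclohex-3-en-1-yl]oxy}silane
Conditions: TMSCl, imidazole, DMF, rt
Reagents that add atoms: chlorotrimethylsilane, C[Si](C)(C)Cl
Why: Silyl ether formation masks the tertiary hydroxyl (future C4–OH) so that the β-oxy aldehyde made next cannot lose water; the stereocentre is not touched.

**Step 2**
Reactants: 2 trimethylsilyl ether of terpinen-4-ol
Product: 3 (3S)-6-oxo-3-(propan-2-yl)-3-[(trimethylsilyl)oxy]heptanal
Conditions: O3, CH2Cl2, −78 °C; then Me2S, −78 °C to rt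
Reagents that add atoms: ozone, [O-][O+]=O
Why: Ozonolysis with reductive work-up cleaves the only C=C bond to the methyl ketone and the aldehyde and leaves the quaternary carbinol centre unchanged.

**Step 3**
Reactants: 3 keto aldehyde
Product: 4 (5R)-2-methyl-5-(propan-2-yl)-5-[(trimethylsilyl)oxy]cyclopent-1-ene-1-carbaldehyde
Conditions: piperidine (0.2 equiv), AcOH (0.2 equiv), toluene, 60 °C
Reagents that add atoms: none
Why: Enamine-mediated intramolecular aldol condensation (aldehyde α-carbon onto the methyl ketone, 5-enolexo-exo-trig, then loss of water) should close ring A as the tetrasubstituted enal, the usual ring contraction of ozonised p-menth-1-enes.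

**Step 4**
Reactants: 4 silyloxy enal
Product: 6 (1R)-2-(hydroxymethyl)-3-methyl-1-(propan-2-yl)cyclopent-2-en-1-ol, via trimethylsilyl ether carbinol 5 (not isolated)
Conditions: NaBH4, CeCl3·7H2O, MeOH, 0 °C; then K2CO3, MeOH, rt
Reagents that add atoms: none
Why: Luche 1,2-reduction of the enal followed by methanolysis of the trimethylsilyl ether in the same flask should give the allylic 1,3-diol; no stereocentre is formed.

**Step 5**
Reactants: 6 allylic 1,3-diol
Product: 7 (7aR)-5-methyl-2,2,7a-tri(propan-2-yl)-4,6,7,7a-tetrahydrocyclopenta[d][1,3,2]dioxasiline (diisopropylsilylene acetal of 6)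
Conditions: i-Pr2Si(OTf)2, 2,6-lutidine, CH2Cl2, 0 °C
Reagents that add atoms: diisopropylsilyl bis(trifluoromethanesulfonate), CC(C)[Si](OS(=O)(=O)C(F)(F)F)(OS(=O)(=O)C(F)(F)F)C(C)C
Why: Standard silylene protection of a 1,3-diol closes the temporary six-membered ring that ties the C4 oxygen to the C6 oxygen through one silicon atom.

**Step 6**
Reactants: 7 silylene acetal
Product: 10 (6aR)-4-methyl-2,2,6a-tri(propan-2-yl)-3,5,6,6a-tetrahydro-2H-cyclopenta[d][1,2]oxasilol-3-ol (both carbinol epimers), via silyloxyallyllithium 8 (not isolated), via lithium silyl alkoxide 9 (not isolated)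
Conditions: t-BuLi, THF, −78 to −20 °C; then AcOH, −78 °C
Reagents that add atoms: none
Why: Proposed new method: deprotonation of the allylic O–CH2 group (C6) gives the α-silyloxy allyllithium 8, in which silicon should shift from oxygen to carbon (1,2-retro-Brook or silyl-Wittig shift) because the lithium alkoxide 9 is more stable than the carbanion, contracting the dioxasilinane to an oxasilolane; the closest known reaction is the retro-Brook rearrangement of lithiated allyl trialkylsilyl ethers to α-silyl allyl alcohols, not yet shown for a cyclic dialkoxysilane; the new carbinol centre is erased in step 7.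

**Step 7**
Reactants: 10 cyclic α-silyl alcohol
Product: 11 (6aR)-4-methyl-2,2,6a-tri(propan-2-yl)-6,6a-dihydro-2H-cyclopenta[d][1,2]oxasilol-3(5H)-one (cyclic acylsilane)
Conditions: Dess–Martin periodinane, NaHCO3, CH2Cl2, 0 °C to rt
Reagents that add atoms: none
Why: Dess–Martin oxidation of an α-silyl alcohol is the usual last step of an acylsilane synthesis and removes the carbinol stereocentre.

**Step 8**
Reactants: 11 cyclic acylsilane; 12 2-(trimethylsilyloxy)buta-1,3-diene
Product: 17 tricyclic enol triflate (ring A, ring B with C5=C6 and C8=C9, C8–OTf, O4 and O6 bridged by Si(i-Pr)2; 1R,4R), via lithium butadienolate 13 (not isolated), via lithium aldolate 14 (not isolated), via dialkenylcyclopropanolate 15 (not isolated), via cycloheptadienolate 16 (not isolated)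
Conditions: 12, MeLi, THF, 0 °C to rt; then 11, −80 to −30 °C; then Comins' reagent, −78 to 0 °C
Reagents that add atoms: N-(5-chloropyridin-2-yl)-1,1,1-trifluoro-N-(trifluoromethanesulfonyl)methanesulfonamide (Comins' reagent), Clc1ccc(N(S(=O)(=O)C(F)(F)F)S(=O)(=O)C(F)(F)F)nc1
Why: Proposed new method: methyllithium turns 12 into the dienolate 13, whose CH2 terminus adds to the acylsilane carbonyl (C7–C6); in the aldolate 14 silicon shifts from C6 to the C6 oxygen (1,2-Brook shift, which expands the oxasilolane to the dioxasilinane) while the C6 carbanion closes on the C8 ketone (3-exo-trig) to the cis-1,2-dialkenylcyclopropanolate 15, and anionic oxy-Cope rearrangement through a boat transition state (C6–C8 broken, C1–C10 formed) gives the cyclohepta-1,4-dienolate 16, which is triflated on oxygen. The closest known reaction is the Brook-rearrangement-mediated [3+4] annulation of trialkylsilyl acryloylsilanes with lithium enolates of alkenyl methyl ketones; new here are the silicon atom tethered through the C4 oxygen and the in situ triflation. Ring B closes by the [3,3] shift (a net (4+3) annulation), the temporary silicon ring by ring expansion, and the cyclopropane only transiently by carbanion addition to the ketone. The one new stereocentre that survives, quaternary C1, is controlled by C4: the O–Si(i-Pr)2–O bridge sits on the β-face beside C6 with one isopropyl group axial, so the C8 alkoxide arm can close on C6 only from the α-face, and the suprafacial Cope shift then joins C10 to C1 on that same face, cis to the C4 isopropyl and trans to the C4 oxygen. The step needs addition at the carbonyl carbon and not at silicon (two branched groups on silicon), a cis arrangement of the two alkenyl groups on the cyclopropane (as in the parent annulation), and trapping of the C8=C9 enolate before proton transfer can move it (no amine present, triflation at −78 °C).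

**Step 9**
Reactants: 17 enol triflate
Product: 18 tricyclic C8-methyl diene (as 17 with CH3 in place of OTf; 1R,4R)
Conditions: MeZnCl, Pd(PPh3)4 (5 mol%), THF, rt to 50 °C
Reagents that add atoms: methylzinc chloride, C[Zn]Cl
Why: Negishi coupling of the enol triflate should install the C8 methyl without moving the C8=C9 double bond, and the silylene enol ether is inert to the organozinc reagent.

**Step 10**
Reactants: 18 silylene enol ether
Product: 19 (3R,3aR,8aR)-3-hydroxy-6,8a-dimethyl-3-(propan-2-yl)-2,3,3a,5,8,8a-hexahydroazulen-4(1H)-one (trans-fused C6 ketol)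
Conditions: HF·pyridine, pyridine, THF, 0 °C to rt
Reagents that add atoms: none
Why: Fluoride-assisted cleavage of the silylene (protodesilylation of the silyl enol ether and of the silyl ether) should release the C6 ketone and the C4 hydroxyl, with C5 protonated from the α-face anti to the silicon bridge; the resulting trans-fused ketol, with C6 cis to the C4 hydroxyl (O–H···O=C hydrogen bond) and trans to isopropyl, is also the epimer expected at equilibrium under these mildly acidic conditions.

**Step 11**
Reactants: 19 ketol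
Product: 20 jaeschkeanadiol, (3R,3aS,4S,8aR)-6,8a-dimethyl-3-(propan-2-yl)-1,2,3,3a,4,5,8,8a-octahydroazulene-3,4-diol
Conditions: Me4NBH(OAc)3, MeCN–AcOH (1:1), −20 °C
Reagents that add atoms: none
Why: Hydroxyl-directed Evans–Saksena reduction: the borohydride bound to the β-oriented C4 oxygen should deliver hydride to the β-face of the C6 ketone, giving the 1,3-anti diol with the C6 hydroxyl α (6S).

**Step 12**
Reactants: 20 jaeschkeanadiol; 21 4-[(tert-butyldimethylsilyl)oxy]benzoic acid
Product: 22 jaeschkeanadiol 6-{4-[(tert-butyldimethylsilyl)oxy]benzoate}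
Conditions: DCC, DMAP, CH2Cl2, rt
Reagents that add atoms: none
Why: Steglich esterification should acylate only the secondary C6 hydroxyl, because the tertiary C4 hydroxyl is too hindered; no stereocentre is affected.

**Step 13**
Reactants: 22 silyl-protected ester
Product: 23 ferutinine
Conditions: TBAF, AcOH, THF, 0 °C
Reagents that add atoms: none
Why: Buffered fluoride cleavage of the aryl silyl ether should free the phenol and leave the benzoate ester and the tertiary alcohol untouched.

**Compound list**

1 | (S)-(+)-terpinen-4-ol, (1S)-4-methyl-1-(propan-2-yl)cyclohex-3-en-1-ol | CC1=CC[C@](O)(C(C)C)CC1 | starting material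
2 | trimethyl{[(1S)-4-methyl-1-(propan-2-yl)cyclohex-3-en-1-yl]oxy}silane | CC1=CC[C@](O[Si](C)(C)C)(C(C)C)CC1 | intermediate
3 | (3S)-6-oxo-3-(propan-2-yl)-3-[(trimethylsilyl)oxy]heptanal | O=CC[C@](O[Si](C)(C)C)(C(C)C)CCC(C)=O | intermediate
4 | (5R)-2-methyl-5-(propan-2-yl)-5-[(trimethylsilyl)oxy]cyclopent-1-ene-1-carbaldehyde | CC1=C(C=O)[C@](O[Si](C)(C)C)(C(C)C)CC1 | intermediate
5 | [(5R)-2-methyl-5-(propan-2-yl)-5-[(trimethylsilyl)oxy]cyclopent-1-en-1-yl]methanol | CC1=C(CO)[C@](O[Si](C)(C)C)(C(C)C)CC1 | intermediate (not isolated)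
6 | (1R)-2-(hydroxymethyl)-3-methyl-1-(propan-2-yl)cyclopent-2-en-1-ol | CC1=C(CO)[C@](O)(C(C)C)CC1 | intermediate
7 | (7aR)-5-methyl-2,2,7a-tri(propan-2-yl)-4,6,7,7a-tetrahydrocyclopenta[d][1,3,2]dioxasiline | CC1=C2CO[Si](C(C)C)(C(C)C)O[C@@]2(C(C)C)CC1 | intermediate
8 | 4-lithio derivative of 7 (α-silyloxy allyllithium, lithium on the O-bearing ring carbon) | CC1=C2C([Li])O[Si](C(C)C)(C(C)C)O[C@@]2(C(C)C)CC1 | intermediate (not isolated)
9 | lithium (6aR)-4-methyl-2,2,6a-tri(propan-2-yl)-3,5,6,6a-tetrahydro-2H-cyclopenta[d][1,2]oxasilol-3-olate (either carbinol epimer) | CC1=C2C(O[Li])[Si](C(C)C)(C(C)C)O[C@@]2(C(C)C)CC1 | intermediate (not isolated)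
10 | (6aR)-4-methyl-2,2,6a-tri(propan-2-yl)-3,5,6,6a-tetrahydro-2H-cyclopenta[d][1,2]oxasilol-3-ol (both carbinol epimers) | CC1=C2C(O)[Si](C(C)C)(C(C)C)O[C@@]2(C(C)C)CC1 | intermediate
11 | (6aR)-4-methyl-2,2,6a-tri(propan-2-yl)-6,6a-dihydro-2H-cyclopenta[d][1,2]oxasilol-3(5H)-one | CC1=C2C(=O)[Si](C(C)C)(C(C)C)O[C@@]2(C(C)C)CC1 | intermediate
12 | 2-(trimethylsilyloxy)buta-1,3-diene | C=CC(=C)O[Si](C)(C)C | starting material
13 | lithium buta-1,3-dien-2-olate | [Li]OC(=C)C=C | intermediate (not isolated)
14 | lithium aldolate: 11 carrying O–Li and a 2-oxobut-3-en-1-yl group on the former carbonyl carbon (either epimer at that carbon) | CC1=C2C(O[Li])(CC(=O)C=C)[Si](C(C)C)(C(C)C)O[C@@]2(C(C)C)CC1 | intermediate (not isolated)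
15 | lithium cis-1,2-dialkenylcyclopropanolate: cyclopropane spiro-fused at C6 to the dioxasiline, C8 bearing O–Li and ethenyl, ethenyl cis to the cyclopentenyl carbon, C8 on the α-face | [Li]O[C@]1(C=C)C[C@]12O[Si](C(C)C)(C(C)C)O[C@@]3(C(C)C)CCC(C)=C23 | intermediate (not isolated)
16 | lithium cyclohepta-1,4-dienolate: ring A, ring B with C5=C6 and C8(OLi)=C9, O4 and O6 bridged by Si(i-Pr)2; 1R,4R | [Li]OC1=CC[C@@]2(C)CC[C@]3(C(C)C)O[Si](C(C)C)(C(C)C)OC(C1)=C23 | intermediate (not isolated)
17 | enol triflate: as 16 with OSO2CF3 on C8; 1R,4R | O=S(=O)(OC1=CC[C@@]2(C)CC[C@]3(C(C)C)O[Si](C(C)C)(C(C)C)OC(C1)=C23)C(F)(F)F | intermediate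
18 | C8-methyl diene: as 17 with CH3 on C8; 1R,4R | CC1=CC[C@@]2(C)CC[C@]3(C(C)C)O[Si](C(C)C)(C(C)C)OC(C1)=C23 | intermediate
19 | (3R,3aR,8aR)-3-hydroxy-6,8a-dimethyl-3-(propan-2-yl)-2,3,3a,5,8,8a-hexahydroazulen-4(1H)-one | CC1=CC[C@@]2(C)CC[C@@](O)(C(C)C)[C@@H]2C(=O)C1 | intermediate
20 | jaeschkeanadiol, (3R,3aS,4S,8aR)-6,8a-dimethyl-3-(propan-2-yl)-1,2,3,3a,4,5,8,8a-octahydroazulene-3,4-diol | CC1=CC[C@@]2(C)CC[C@@](O)(C(C)C)[C@@H]2[C@@H](O)C1 | intermediate
21 | 4-[(tert-butyldimethylsilyl)oxy]benzoic acid | OC(=O)c1ccc(O[Si](C)(C)C(C)(C)C)cc1 | starting material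
22 | (3R,3aS,4S,8aR)-3-hydroxy-6,8a-dimethyl-3-(propan-2-yl)-1,2,3,3a,4,5,8,8a-octahydroazulen-4-yl 4-[(tert-butyldimethylsilyl)oxy]benzoate | CC1=CC[C@@]2(C)CC[C@@](O)(C(C)C)[C@@H]2[C@@H](OC(=O)c2ccc(O[Si](C)(C)C(C)(C)C)cc2)C1 | intermediate
23 | ferutinine, (3R,3aS,4S,8aR)-3-hydroxy-6,8a-dimethyl-3-(propan-2-yl)-1,2,3,3a,4,5,8,8a-octahydroazulen-4-yl 4-hydroxybenzoate | CC1=CC[C@@]2(C)CC[C@@](O)(C(C)C)[C@@H]2[C@@H](OC(=O)c2ccc(O)cc2)C1 | target

**Step count and risks**

Total step count: 13. Longest linear sequence: 13 steps (1 to 23).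

Steps most likely to fail:

Step 8 (proposed new method). The silicon–carbon bond held in the five-membered ring is poorly aligned with the alkene π-system, so the Brook shift may be slow and the aldolate may revert or simply be protonated. Attack of the enolate at silicon, and erosion of the facial control at C1, are further risks. The fallback uses the established untethered annulation; it sets out from 4 and returns at 19. PhMe2SiLi (THF, −78 °C) should add to the aldehyde of 4 to give the α-silyl carbinol F1, and Dess–Martin oxidation should give the acyclic acylsilane F2. Annulation of F2 with dienolate 13 and triflation with Comins' reagent should give the bis(silyl ether) enol triflate F3, and Negishi methylation the diene F4. HF·pyridine then removes both silyl groups to give 19. Facial control at C1 would then rest only on the size of the C4 silyl ether, which can be enlarged from step 1 (triethylsilyl or tert-butyldimethylsilyl).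

Step 6 (proposed new method). Metalation may occur at the C1 methyl or the ring methylene instead of C6, the alkyllithium may attack silicon, or the dialkoxysilyl group may be reluctant to migrate. The fallback uses the dithiane route to acylsilanes; it sets out from 4 and returns at 11. Propane-1,3-dithiol and BF3·OEt2 should convert 4 into the hydroxy dithiane F5 (the trimethylsilyl ether is lost on work-up). Double deprotonation (n-BuLi, 2 equiv) and ring-closing C,O-silylation with i-Pr2SiCl2 should give the spiro silyl dithiane F6. Dithiane hydrolysis (MeI, CaCO3, aqueous MeCN) should then give 11.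

Step 11. The hindered tertiary hydroxyl may exchange slowly with the triacetoxyborohydride, so that hydride delivery is incomplete and facial selectivity at C6 is poor. The fallback sets out from 19 and returns at 22. An undirected reduction with the bulky LiBH(s-Bu)3 (THF, −78 °C) should attack the less hindered α-face and give 6-epi-jaeschkeanadiol F7. Mitsunobu esterification of F7 with acid 21 (PPh3, DIAD, toluene) inverts C6 and should give 22 directly.

**Further compounds**

F1 | step 8 | [dimethyl(phenyl)silyl][(5R)-2-methyl-5-(propan-2-yl)-5-[(trimethylsilyl)oxy]cyclopent-1-en-1-yl]methanol (carbinol epimers) | CC1=C(C(O)[Si](C)(C)c2ccccc2)[C@](O[Si](C)(C)C)(C(C)C)CC1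
F2 | step 8 | [dimethyl(phenyl)silyl][(5R)-2-methyl-5-(propan-2-yl)-5-[(trimethylsilyl)oxy]cyclopent-1-en-1-yl]methanone | CC1=C(C(=O)[Si](C)(C)c2ccccc2)[C@](O[Si](C)(C)C)(C(C)C)CC1
F3 | step 8 | bicyclic enol triflate: ring A, ring B with C5=C6 and C8=C9, C4–OSiMe3, C6–OSiMe2Ph, C8–OTf; 1R,4R | O=S(=O)(OC1=CC[C@@]2(C)CC[C@@](O[Si](C)(C)C)(C(C)C)C2=C(O[Si](C)(C)c2ccccc2)C1)C(F)(F)F
F4 | step 8 | bicyclic diene: as F3 with CH3 on C8; 1R,4R | CC1=CC[C@@]2(C)CC[C@@](O[Si](C)(C)C)(C(C)C)C2=C(O[Si](C)(C)c2ccccc2)C1
F5 | step 6 | (1R)-2-(1,3-dithian-2-yl)-3-methyl-1-(propan-2-yl)cyclopent-2-en-1-ol | CC1=C(C2SCCCS2)[C@](O)(C(C)C)CC1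
F6 | step 6 | spiro 1,3-dithiane of 11 (dithiane carbon in place of the carbonyl carbon) | CC1=C2C3(SCCCS3)[Si](C(C)C)(C(C)C)O[C@@]2(C(C)C)CC1
F7 | step 11 | 6-epi-jaeschkeanadiol, (3R,3aS,4R,8aR)-6,8a-dimethyl-3-(propan-2-yl)-1,2,3,3a,4,5,8,8a-octahydroazulene-3,4-diol | CC1=CC[C@@]2(C)CC[C@@](O)(C(C)C)[C@@H]2[C@H](O)C1
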